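**Retrosynthetic overview**
1. Target 14 ← 13 by removal of three MOM ethers (O5 and O7 on ring A, O4' on ring B); nothing else changes after the key step.
2. 13 ← 12 by disconnecting C3–C4 of ring C. The enabling feature is that ring C is just C4(=O)–C3H2–C2H(O1)(ring B aryl): a formyl C–H on C4a of ring A added across the enol ether O1–C2(aryl)=C3H2, with the only stereocenter, C2, β to the ketone where the hydride lands.
3. 12 ← aryl ester 9 by carbonyl methylenation (C3 comes from a titanium methylidene) and adjustment of a hindered methyl ester (future C4) to the aldehyde; 9 ← phenol 3 (ring A) + acid 7 (ring B).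
4. Ring A comes from methyl 2,4,6-trihydroxybenzoate by double C-prenylation; its two ortho hydroxyls (future O1 and O5) are equivalent, so the ester is unambiguous. Ring B comes from 5-bromovanillin by Stille prenylation.
5. Order of ring formation: rings A and B are bought as arenes; ring C, the only ring made, is closed last (step 10) together with C2.

Key step: step 10

Remark: C2 of the target is read as (S) (O1 > ring B carbon > C3 > H). The bisphosphine enantiomer that gives (S) must be fixed in a first run.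
Abbreviations: prenyl = 3-methylbut-2-en-1-yl; MOM = methoxymethyl; ArB = 3-methoxy-4-(methoxymethoxy)-5-prenylphenyl.

**Step 1**
Reactants: 1 methyl 2,4,6-trihydroxybenzoate
Product: 2 methyl 2,4,6-trihydroxy-3,5-diprenylbenzoate
Conditions: prenyl bromide (2.1 equiv), DBU (2.2 equiv), THF, 0 °C to rt
Reagents that add atoms: prenyl bromide (1-bromo-3-methylbut-2-ene), CC(C)=CCBr
Why: Phenolate C-alkylation, in which the deprotonated phloroglucinol carboxylate attacks the allylic bromide through its only two free ring carbons (C3 and C5, equivalent by symmetry) and rearomatizes, the amidine base in an aprotic solvent being chosen to favour C- over O-alkylation.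

**Step 2**
Reactants: 2 methyl 2,4,6-trihydroxy-3,5-diprenylbenzoate
Product: 3 methyl 2-hydroxy-4,6-bis(methoxymethoxy)-3,5-diprenylbenzoate
Conditions: MOMCl (2.2 equiv), i-Pr2NEt, CH2Cl2, 0 °C
Reagents that add atoms: chloromethyl methyl ether, COCCl
Why: Williamson-type O-alkylation should go to the two hydroxyls not held in the hydrogen bond to the ester carbonyl, leaving one ortho hydroxyl (the future O1) free, and it does not matter which one because the two are equivalent.

**Step 3**
Reactants: 4 5-bromovanillin (3-bromo-4-hydroxy-5-methoxybenzaldehyde)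
Product: 5 3-bromo-5-methoxy-4-(methoxymethoxy)benzaldehyde
Conditions: MOMCl (1.3 equiv), i-Pr2NEt, CH2Cl2, 0 °C to rt
Reagents that add atoms: chloromethyl methyl ether, COCCl
Why: Williamson-type O-alkylation masks the acidic phenol before cross-coupling and gives ring B the same protecting group as ring A for one final deprotection.

**Step 4**
Reactants: 5 3-bromo-5-methoxy-4-(methoxymethoxy)benzaldehyde
Product: 6 3-methoxy-4-(methoxymethoxy)-5-prenylbenzaldehyde
Conditions: tributyl(prenyl)stannane (1.3 equiv), Pd(PPh3)4 (5 mol %), DMF, 95 °C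
Reagents that add atoms: tributyl(3-methylbut-2-en-1-yl)stannane, CCCC[Sn](CCCC)(CCCC)CC=C(C)C
Why: Stille coupling, in which the aryl bromide (activated by the para formyl group) adds to zerovalent palladium, the allyl group is transferred from tin with bond formation at its unsubstituted terminus, and reductive elimination should give the linear prenyl arene with the aldehyde untouched.

**Step 5**
Reactants: 6 3-methoxy-4-(methoxymethoxy)-5-prenylbenzaldehyde
Product: 7 3-methoxy-4-(methoxymethoxy)-5-prenylbenzoic acid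
Conditions: NaClO2, NaH2PO4, 2-methylbut-2-ene (excess), t-BuOH/H2O, 0 °C to rt
Reagents that add atoms: sodium chlorite, [Na+].[O-]Cl=O
Why: Pinnick oxidation, with 2-methylbut-2-ene taking up the hypochlorous acid that would otherwise attack the prenyl group and a buffer mild enough to keep the MOM ether.

**Step 6**
Reactants: 7 3-methoxy-4-(methoxymethoxy)-5-prenylbenzoic acid; 3 methyl 2-hydroxy-4,6-bis(methoxymethoxy)-3,5-diprenylbenzoate
Product: 9 methyl 2-[(ArB-carbonyl)oxy]-4,6-bis(methoxymethoxy)-3,5-diprenylbenzoate, via aroyl chloride 8 (not isolated)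
Conditions: 1-chloro-N,N,2-trimethylprop-1-en-1-amine (1.1 equiv), CH2Cl2, 0 °C; then 3, Et3N, DMAP (0.2 equiv), rt
Reagents that add atoms: 1-chloro-N,N,2-trimethylprop-1-en-1-amine, CC(C)=C(Cl)N(C)C (gives only the chlorine of the non-isolated 8; no atom of it remains in 9)
Why: The α-chloroenamine makes the acyl chloride without releasing HCl, so the MOM ethers survive, and DMAP-catalysed acylation through the acylpyridinium ion should then esterify the hindered, hydrogen-bonded phenol of 3.

**Step 7**
Reactants: 9 methyl 2-[(ArB-carbonyl)oxy]-4,6-bis(methoxymethoxy)-3,5-diprenylbenzoate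
Product: 10 methyl 2-[(1-ArB-ethenyl)oxy]-4,6-bis(methoxymethoxy)-3,5-diprenylbenzoate
Conditions: Cp2Ti(μ-Cl)(μ-CH2)AlMe2 (1.2 equiv), pyridine, THF/toluene, −40 to 0 °C; aq NaOH quench; basic Al2O3
Reagents that add atoms: Cp2Ti(μ-Cl)(μ-CH2)AlMe2, C[Al-]1(C)C[Ti]([Cl+]1)(C1C=CC=C1)C1C=CC=C1
Why: Tebbe methylenation, in which Cp2Ti=CH2 adds [2+2] to the aryl ester carbonyl and the oxatitanacyclobutane cycloreverts to the enol ether, the aryl ester being expected to react first because it is the more electrophilic carbonyl while the methyl ester is twisted and shielded between two ortho oxygen substituents, and the trisubstituted prenyl alkenes being inert.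

**Step 8**
Reactants: 10 methyl 2-[(1-ArB-ethenyl)oxy]-4,6-bis(methoxymethoxy)-3,5-diprenylbenzoate
Product: 11 {2-[(1-ArB-ethenyl)oxy]-4,6-bis(methoxymethoxy)-3,5-diprenylphenyl}methanol
Conditions: i-Bu2AlH (3 equiv), toluene, −78 to 0 °C; aq potassium sodium tartrate
Reagents that add atoms: none
Why: Hydride reduction of the benzoate to the primary alcohol by a small, Lewis acidic aluminium hydride that should reach the hindered ester and leave the enol ether, MOM ethers and alkenes alone, with a neutral work-up for the acid-labile enol ether.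

**Step 9**
Reactants: 11 {2-[(1-ArB-ethenyl)oxy]-4,6-bis(methoxymethoxy)-3,5-diprenylphenyl}methanol
Product: 12 2-[(1-ArB-ethenyl)oxy]-4,6-bis(methoxymethoxy)-3,5-diprenylbenzaldehyde
Conditions: MnO2 (activated, 15 equiv), CH2Cl2, rt
Reagents that add atoms: none
Why: Heterogeneous MnO2 oxidation of the electron-rich benzylic alcohol should stop at the aldehyde under neutral conditions, as the acid-labile α-aryl enol ether requires.

**Step 10**
Reactants: 12 2-[(1-ArB-ethenyl)oxy]-4,6-bis(methoxymethoxy)-3,5-diprenylbenzaldehyde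
Product: 13 (2S)-2-ArB-5,7-bis(methoxymethoxy)-6,8-diprenyl-2,3-dihydro-4H-chromen-4-one
Conditions: [Rh(cod)Cl]2 (2.5 mol %), DTBM-SEGPHOS (5 mol %, the enantiomer that delivers (2S)-13), Na[B(3,5-(CF3)2C6H3)4] (5 mol %), 1,4-dioxane, 60 °C
Reagents that add atoms: none
Why: Proposed new method: the formyl C–H bond of 12 adds oxidatively to the cationic monovalent rhodium bisphosphine complex to give an acyl hydride of trivalent rhodium, the tethered enol ether inserts into Rh–H with hydride going to C2 and rhodium to the terminal C3, and C–C reductive elimination forms the C3–C4 bond. The closest known reaction type is the enantioselective rhodium-catalysed intramolecular endo hydroacylation of 1,1-disubstituted alkenes by aryl aldehydes (2-(1-substituted vinyl)benzaldehydes to 3-substituted indanones, N-(1-substituted vinyl)indole-2-carbaldehydes to pyrroloindolones, ortho-allylbenzaldehydes to six-membered benzo-fused ketones); new here are the aryl enol ether as the alkene and a six-membered ring with oxygen in the tether. Ring C closes in the 6-endo-trig mode, both alkene carbons ending inside the pyranone ring. The C2 stereocenter is set in the hydride insertion by the chiral bisphosphine, which selects one enantiotopic face of the prochiral enol ether (catalyst control, no substrate stereocenter). Regioselectivity (acyl to C3 rather than to C2, which would give a five-membered ketone with a quaternary carbon) should follow from the 1,1-disubstitution, since a tertiary alkyl rhodium is disfavoured, and chemoselectivity over the three prenyl groups from their trisubstitution and their distance from the formyl group. The competing paths are decarbonylation and β-aryloxy elimination from the C3-bound alkyl rhodium, which the chelating bisphosphine, the ortho ether oxygens and the non-coordinating counterion are expected to slow.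

**Step 11**
Reactants: 13 (2S)-2-ArB-5,7-bis(methoxymethoxy)-6,8-diprenyl-2,3-dihydro-4H-chromen-4-one
Product: 14 (2S)-5,7-dihydroxy-2-(4-hydroxy-3-methoxy-5-prenylphenyl)-6,8-diprenyl-2,3-dihydro-4H-chromen-4-one (target)
Conditions: 3 M aq HCl, MeOH, 40 °C
Reagents that add atoms: none
Why: Acid-catalysed acetal exchange should transfer the three methoxymethyl groups to methanol, acid being chosen over base because a flavanone with free 5- and 4'-hydroxyls opens to the chalcone and racemizes under base whereas C2 should be untouched here.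

**Compound list**
1 | methyl 2,4,6-trihydroxybenzoate | COC(=O)c1c(O)cc(O)cc1O | starting material
2 | methyl 2,4,6-trihydroxy-3,5-bis(3-methylbut-2-en-1-yl)benzoate | COC(=O)c1c(O)c(CC=C(C)C)c(O)c(CC=C(C)C)c1O | intermediate
3 | methyl 2-hydroxy-4,6-bis(methoxymethoxy)-3,5-bis(3-methylbut-2-en-1-yl)benzoate | COC(=O)c1c(O)c(CC=C(C)C)c(OCOC)c(CC=C(C)C)c1OCOC | intermediate
4 | 3-bromo-4-hydroxy-5-methoxybenzaldehyde (5-bromovanillin) | COc1cc(C=O)cc(Br)c1O | starting material
5 | 3-bromo-5-methoxy-4-(methoxymethoxy)benzaldehyde | COc1cc(C=O)cc(Br)c1OCOC | intermediate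
6 | 3-methoxy-4-(methoxymethoxy)-5-(3-methylbut-2-en-1-yl)benzaldehyde | COc1cc(C=O)cc(CC=C(C)C)c1OCOC | intermediate
7 | 3-methoxy-4-(methoxymethoxy)-5-(3-methylbut-2-en-1-yl)benzoic acid | COc1cc(C(=O)O)cc(CC=C(C)C)c1OCOC | intermediate
8 | 3-methoxy-4-(methoxymethoxy)-5-(3-methylbut-2-en-1-yl)benzoyl chloride | COc1cc(C(=O)Cl)cc(CC=C(C)C)c1OCOC | intermediate
9 | methyl 2-{[3-methoxy-4-(methoxymethoxy)-5-(3-methylbut-2-en-1-yl)benzoyl]oxy}-4,6-bis(methoxymethoxy)-3,5-bis(3-methylbut-2-en-1-yl)benzoate | COc1cc(C(=O)Oc2c(C(=O)OC)c(OCOC)c(CC=C(C)C)c(OCOC)c2CC=C(C)C)cc(CC=C(C)C)c1OCOC | intermediate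
10 | methyl 2-({1-[3-methoxy-4-(methoxymethoxy)-5-(3-methylbut-2-en-1-yl)phenyl]ethenyl}oxy)-4,6-bis(methoxymethoxy)-3,5-bis(3-methylbut-2-en-1-yl)benzoate | COc1cc(C(=C)Oc2c(C(=O)OC)c(OCOC)c(CC=C(C)C)c(OCOC)c2CC=C(C)C)cc(CC=C(C)C)c1OCOC | intermediate
11 | [2-({1-[3-methoxy-4-(methoxymethoxy)-5-(3-methylbut-2-en-1-yl)phenyl]ethenyl}oxy)-4,6-bis(methoxymethoxy)-3,5-bis(3-methylbut-2-en-1-yl)phenyl]methanol | COc1cc(C(=C)Oc2c(CO)c(OCOC)c(CC=C(C)C)c(OCOC)c2CC=C(C)C)cc(CC=C(C)C)c1OCOC | intermediate
12 | 2-({1-[3-methoxy-4-(methoxymethoxy)-5-(3-methylbut-2-en-1-yl)phenyl]ethenyl}oxy)-4,6-bis(methoxymethoxy)-3,5-bis(3-methylbut-2-en-1-yl)benzaldehyde | COc1cc(C(=C)Oc2c(C=O)c(OCOC)c(CC=C(C)C)c(OCOC)c2CC=C(C)C)cc(CC=C(C)C)c1OCOC | intermediate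
13 | (2S)-5,7-bis(methoxymethoxy)-2-[3-methoxy-4-(methoxymethoxy)-5-(3-methylbut-2-en-1-yl)phenyl]-6,8-bis(3-methylbut-2-en-1-yl)-2,3-dihydro-4H-chromen-4-one | COc1cc([C@@H]2CC(=O)c3c(OCOC)c(CC=C(C)C)c(OCOC)c(CC=C(C)C)c3O2)cc(CC=C(C)C)c1OCOC | intermediate
14 | (2S)-5,7-dihydroxy-2-[4-hydroxy-3-methoxy-5-(3-methylbut-2-en-1-yl)phenyl]-6,8-bis(3-methylbut-2-en-1-yl)-2,3-dihydro-4H-chromen-4-one (CNP0235424.1) | COc1cc([C@@H]2CC(=O)c3c(O)c(CC=C(C)C)c(O)c(CC=C(C)C)c3O2)cc(CC=C(C)C)c1O | target

**Step count**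
Total: 11 steps. Longest linear sequence: 9 steps (4 → 14 through steps 3 to 11); the ring A branch (steps 1 and 2) joins at step 6.

**Steps most likely to fail**

Step 10 (proposed new method). The acyl rhodium hydride may lose CO before the hindered enol ether inserts, the C3-bound alkyl rhodium may undergo β-aryloxy elimination, or hydride insertion may show poor facial selectivity. The fallback uses known chalcone chemistry; it sets out from aldehyde 6 and comes back at 13. Commercial 1-(2,4,6-trihydroxyphenyl)ethanone is C-diprenylated as in step 1 to give 1-[2,4,6-trihydroxy-3,5-bis(3-methylbut-2-en-1-yl)phenyl]ethanone F1. Bis-MOM protection as in step 2 gives 1-[2-hydroxy-4,6-bis(methoxymethoxy)-3,5-bis(3-methylbut-2-en-1-yl)phenyl]ethanone F2. Claisen–Schmidt condensation of F2 with 6 (KOH, EtOH, rt) should give (E)-1-[2-hydroxy-4,6-bis(methoxymethoxy)-3,5-bis(3-methylbut-2-en-1-yl)phenyl]-3-[3-methoxy-4-(methoxymethoxy)-5-(3-methylbut-2-en-1-yl)phenyl]prop-2-en-1-one F3. Oxa-Michael ring closure (NaOAc, EtOH, reflux) gives rac-5,7-bis(methoxymethoxy)-2-[3-methoxy-4-(methoxymethoxy)-5-(3-methylbut-2-en-1-yl)phenyl]-6,8-bis(3-methylbut-2-en-1-yl)-2,3-dihydro-4H-chromen-4-one F4. Preparative HPLC on a chiral stationary phase then separates the (S)-enantiomer, which is 13.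

Step 7. The methylidene may also attack the methyl ester, and the α-aryl enol ether may hydrolyse during isolation. The fallback carries the future C4 as a silyl-protected alcohol through the methylenation, so no second ester is present; it sets out from 3 and comes back at 11. Reduction of 3 (LiAlH4, THF, 0 °C) gives 2-(hydroxymethyl)-3,5-bis(methoxymethoxy)-4,6-bis(3-methylbut-2-en-1-yl)phenol F5, used at once. Silylation of the primary alcohol (TBSCl, imidazole, CH2Cl2, −20 °C) gives 2-{[(tert-butyldimethylsilyl)oxy]methyl}-3,5-bis(methoxymethoxy)-4,6-bis(3-methylbut-2-en-1-yl)phenol F6. Acylation with 8 as in step 6 gives 2-{[(tert-butyldimethylsilyl)oxy]methyl}-3,5-bis(methoxymethoxy)-4,6-bis(3-methylbut-2-en-1-yl)phenyl 3-methoxy-4-(methoxymethoxy)-5-(3-methylbut-2-en-1-yl)benzoate F7. Methylenation as in step 7 gives tert-butyl{[2-({1-[3-methoxy-4-(methoxymethoxy)-5-(3-methylbut-2-en-1-yl)phenyl]ethenyl}oxy)-4,6-bis(methoxymethoxy)-3,5-bis(3-methylbut-2-en-1-yl)phenyl]methoxy}dimethylsilane F8. Desilylation (n-Bu4NF, THF, 0 °C) gives 11.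

Step 1. O-alkylation may compete with C-alkylation, and over-alkylation may dearomatize the ring. The fallback places both prenyl groups by cross-coupling at halogenated positions; it sets out from 1 and comes back at 3. Bis-MOM protection of 1 as in step 2 gives methyl 2-hydroxy-4,6-bis(methoxymethoxy)benzoate F9. Iodination of the two remaining ring positions (N-iodosuccinimide, 2.2 equiv, DMF, rt) gives methyl 2-hydroxy-3,5-diiodo-4,6-bis(methoxymethoxy)benzoate F10. Double Stille coupling under the conditions of step 4 (tributyl(prenyl)stannane, Pd(PPh3)4, DMF, 95 °C) gives 3.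

**Further compounds**
F1 | step 10 | 1-[2,4,6-trihydroxy-3,5-bis(3-methylbut-2-en-1-yl)phenyl]ethanone | CC(=O)c1c(O)c(CC=C(C)C)c(O)c(CC=C(C)C)c1O
F2 | step 10 | 1-[2-hydroxy-4,6-bis(methoxymethoxy)-3,5-bis(3-methylbut-2-en-1-yl)phenyl]ethanone | CC(=O)c1c(O)c(CC=C(C)C)c(OCOC)c(CC=C(C)C)c1OCOC
F3 | step 10 | (E)-1-[2-hydroxy-4,6-bis(methoxymethoxy)-3,5-bis(3-methylbut-2-en-1-yl)phenyl]-3-[3-methoxy-4-(methoxymethoxy)-5-(3-methylbut-2-en-1-yl)phenyl]prop-2-en-1-one | COc1cc(/C=C/C(=O)c2c(O)c(CC=C(C)C)c(OCOC)c(CC=C(C)C)c2OCOC)cc(CC=C(C)C)c1OCOC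
F4 | step 10 | rac-5,7-bis(methoxymethoxy)-2-[3-methoxy-4-(methoxymethoxy)-5-(3-methylbut-2-en-1-yl)phenyl]-6,8-bis(3-methylbut-2-en-1-yl)-2,3-dihydro-4H-chromen-4-one | COc1cc(C2CC(=O)c3c(OCOC)c(CC=C(C)C)c(OCOC)c(CC=C(C)C)c3O2)cc(CC=C(C)C)c1OCOC
F5 | step 7 | 2-(hydroxymethyl)-3,5-bis(methoxymethoxy)-4,6-bis(3-methylbut-2-en-1-yl)phenol | OCc1c(O)c(CC=C(C)C)c(OCOC)c(CC=C(C)C)c1OCOC
F6 | step 7 | 2-{[(tert-butyldimethylsilyl)oxy]methyl}-3,5-bis(methoxymethoxy)-4,6-bis(3-methylbut-2-en-1-yl)phenol | CC(C)(C)[Si](C)(C)OCc1c(O)c(CC=C(C)C)c(OCOC)c(CC=C(C)C)c1OCOC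
F7 | step 7 | 2-{[(tert-butyldimethylsilyl)oxy]methyl}-3,5-bis(methoxymethoxy)-4,6-bis(3-methylbut-2-en-1-yl)phenyl 3-methoxy-4-(methoxymethoxy)-5-(3-methylbut-2-en-1-yl)benzoate | COc1cc(C(=O)Oc2c(CO[Si](C)(C)C(C)(C)C)c(OCOC)c(CC=C(C)C)c(OCOC)c2CC=C(C)C)cc(CC=C(C)C)c1OCOC
F8 | step 7 | tert-butyl{[2-({1-[3-methoxy-4-(methoxymethoxy)-5-(3-methylbut-2-en-1-yl)phenyl]ethenyl}oxy)-4,6-bis(methoxymethoxy)-3,5-bis(3-methylbut-2-en-1-yl)phenyl]methoxy}dimethylsilane | COc1cc(C(=C)Oc2c(CO[Si](C)(C)C(C)(C)C)c(OCOC)c(CC=C(C)C)c(OCOC)c2CC=C(C)C)cc(CC=C(C)C)c1OCOC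
F9 | step 1 | methyl 2-hydroxy-4,6-bis(methoxymethoxy)benzoate | COC(=O)c1c(O)cc(OCOC)cc1OCOC
F10 | step 1 | methyl 2-hydroxy-3,5-diiodo-4,6-bis(methoxymethoxy)benzoate | COC(=O)c1c(O)c(I)c(OCOC)c(I)c1OCOC
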